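Numbering: ring B (quinone) = C1(=O), C2(OH), C3(side chain), C4(=O), C4a, C8a. Ring A = C4a, C5(OMe), C6(OMe), C7(H), C8(OMe), C8a.
Cuts: first the O–tBu bond at C2 (protecting group). Then C1–C8a, which unfolds ring B through the vinylketene O=C1=C2(OtBu)–C3(R)=C4(OSiMe3)–aryl into a 4-aryl-4-silyloxycyclobutenone (temporary four-membered ring C1–C2–C3–C4). Then C3–CH2 (side chain) and C4–C4a (aryl).
Enabling feature: C1–C2–C3–C4 of ring B is a four-carbon chain with oxygen on C1, C2 and C4, which is a squaric acid skeleton. Ring A offers the ketene only one open ortho position, C8a–H (ortho to C8–OMe, para to C6–OMe), because the other ortho carbon C5 carries OMe.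
Forward: ring A is bought and trimmed to the aryl bromide (steps 1–2) and joined to di-tert-butyl squarate at C4–C4a (step 3). The side chain is joined at C3 with a 1,3-carbonyl transposition that moves C=O to C1 (step 4), and the alcohol is acetylated (step 5). Ring B arises by 4π opening, 6π closure and oxidation (step 6), and the tert-butyl group leaves (step 7).
Stereochemistry: the one stereocentre is bought as (S)-propylene oxide and its C–O bond is never broken. The ring carbinol centre C4 forms without control and vanishes in step 6.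

Key step: step 6

Assumption: di-tert-butyl squarate is taken to be purchasable, and the Why lines use the target numbering given above for all intermediates.

Step 1
Reactants: 1 3-bromo-4,5-dimethoxybenzaldehyde
Product: 3 3-bromo-4,5-dimethoxyphenol, via aryl formate 2 (not isolated)
Conditions: mCPBA, CH2Cl2, 0 °C to rt; aq. NaHCO3 wash; then K2CO3 (cat.), MeOH, rt
Reagents that add atoms: mCPBA, OOC(=O)c1cccc(Cl)c1
Why: Baeyer–Villiger oxidation, in which the electron-rich aryl group (OMe para to CHO) migrates in preference to H, followed by transesterification of the aryl formate with methanol.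

Step 2
Reactants: 3 3-bromo-4,5-dimethoxyphenol
Product: 4 1-bromo-2,3,5-trimethoxybenzene
Conditions: MeI, K2CO3, acetone, reflux
Reagents that add atoms: methyl iodide, CI
Why: Williamson ether synthesis (SN2 of the phenoxide on MeI) on an unhindered phenol, with the aryl bromide inert.

Step 3
Reactants: 4 1-bromo-2,3,5-trimethoxybenzene; 5 di-tert-butyl squarate (3,4-di-tert-butoxycyclobut-3-ene-1,2-dione)
Product: 8 racemic 2,3-di-tert-butoxy-4-(2,3,5-trimethoxyphenyl)-4-(trimethylsilyloxy)cyclobut-2-en-1-one, via aryllithium 6 (not isolated), via lithium alkoxide 7 (not isolated)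
Conditions: n-BuLi, THF, −78 °C; cannulated into 5, THF, −78 °C; TMSCl, −78 °C to rt
Reagents that add atoms: chlorotrimethylsilane, C[Si](C)(C)Cl
Why: Bromine–lithium exchange outruns ortho-lithiation at −78 °C, aryllithiums add 1,2 to one of the two equivalent squarate carbonyl groups (bond C4–C4a), and O-silylation blocks the carbinol oxygen for steps 4 and 5, the new centre C4 being formed racemic and erased in step 6.

Step 4
Reactants: 8 racemic 2,3-di-tert-butoxy-4-(2,3,5-trimethoxyphenyl)-4-(trimethylsilyloxy)cyclobut-2-en-1-one; 9 (S)-propylene oxide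
Product: 13 2-tert-butoxy-3-[(2S)-2-hydroxypropyl]-4-(2,3,5-trimethoxyphenyl)-4-(trimethylsilyloxy)cyclobut-2-en-1-one (both C4 epimers), via beta-lithioalkoxide 10 (not isolated), via dilithium dialkoxide 11 (not isolated), via side-chain trifluoroacetate 12 (not isolated)
Conditions: Li, 4,4'-di-tert-butylbiphenyl (DTBB), THF, 0 °C (LiDTBB, 2 equiv per 9); 9, −78 °C; 8, THF, −78 °C; (CF3CO)2O, −78 to 0 °C; aq. NaHCO3 work-up; MeOH, NaHCO3 (cat.), rt
Reagents that add atoms: none
Why: Reductive lithiation of a monoalkyl epoxide by an arene radical anion cleaves the less substituted C–O bond and gives the primary organolithium 10 with the stereocentre untouched (S retained), 10 adds 1,2 to the remaining carbonyl (future C3), and trifluoroacetylation and ionisation of the tertiary allylic oxygen give a cation that the tert-butoxy group on future C1 stabilises and that sheds isobutene, a Stork–Danheiser-type 1,3-carbonyl transposition that sets C1=O, C2–OtBu and the C3 side chain next to C4.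

Step 5
Reactants: 13 2-tert-butoxy-3-[(2S)-2-hydroxypropyl]-4-(2,3,5-trimethoxyphenyl)-4-(trimethylsilyloxy)cyclobut-2-en-1-one
Product: 14 (2S)-1-[2-tert-butoxy-3-oxo-4-(2,3,5-trimethoxyphenyl)-4-(trimethylsilyloxy)cyclobut-1-en-1-yl]propan-2-yl acetate (both C4 epimers)
Conditions: Ac2O, pyridine, DMAP (cat.), CH2Cl2, 0 °C to rt
Reagents that add atoms: acetic anhydride, CC(=O)OC(C)=O
Why: DMAP-catalysed acylation of the only free hydroxyl group (the tertiary one is silylated) leaves the C–O bond at the stereocentre untouched and masks the oxygen that would otherwise trap the ketene of step 6 as a lactone.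

Step 6
Reactants: 14 (2S)-1-[2-tert-butoxy-3-oxo-4-(2,3,5-trimethoxyphenyl)-4-(trimethylsilyloxy)cyclobut-1-en-1-yl]propan-2-yl acetate
Product: 18 3-[(2S)-2-acetoxypropyl]-2-tert-butoxy-5,6,8-trimethoxy-1,4-naphthoquinone, via vinylketene 15 (not isolated), via 8a-H dienone 16 (not isolated), via silyl hydroquinone 17 (not isolated)
Conditions: toluene, 110 °C, Ar, base-washed glass; cool to rt; Ag2O, rt
Reagents that add atoms: none
Why: Heating opens the strained ring of 14 by conrotatory 4π electrocyclic cleavage of the C1–C4 bond, and the donor OSiMe3 group on C4 rotates outward (torquoselectivity), so the aryl group turns inward and ends cis to the ketene in 15. The ketene C1=C2, the C3=C4 bond and the C4a=C8a bond of ring A then form a hexatriene that closes by disrotatory 6π electrocyclisation (six-membered ring B, new bond C1–C8a) to dienone 16, which tautomerises to naphthol 17, and Ag2O takes 17 to quinone 18 with loss of the silyl helper. The closest known reaction type is the Moore rearrangement of 4-aryl-4-oxycyclobutenones. Site selectivity is secured by ring A itself, because closure at the OMe-bearing ortho carbon C5 cannot rearomatise and is reversible, whereas C8a carries H and is activated by the ortho C8–OMe and the para C6–OMe. The order of groups around ring B (C2–O next to the new bond, side chain next to C4) is fixed by the substitution pattern of the cyclobutenone and cannot scramble. No lasting stereocentre is made, since C4 becomes sp2 so that both epimers of 14 converge, the C8a centre of 16 is transient, and the side-chain centre is remote and untouched.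

Step 7
Reactants: 18 3-[(2S)-2-acetoxypropyl]-2-tert-butoxy-5,6,8-trimethoxy-1,4-naphthoquinone
Product: 19 3-[(2S)-2-acetoxypropyl]-2-hydroxy-5,6,8-trimethoxy-1,4-naphthoquinone (target)
Conditions: CF3CO2H, CH2Cl2, 0 °C
Reagents that add atoms: none
Why: Acidolysis (E1) of a tert-butyl vinylogous ester, in which protonation of the C4 carbonyl makes the 2-oxyquinone a good leaving group for the tert-butyl cation (lost as isobutene), while the methyl ethers and the secondary acetate do not ionise.

Compound list
1 | 3-bromo-4,5-dimethoxybenzaldehyde | O=Cc1cc(Br)c(OC)c(OC)c1 | starting material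
2 | 3-bromo-4,5-dimethoxyphenyl formate | O=COc1cc(Br)c(OC)c(OC)c1 | intermediate
3 | 3-bromo-4,5-dimethoxyphenol | Oc1cc(Br)c(OC)c(OC)c1 | intermediate
4 | 1-bromo-2,3,5-trimethoxybenzene | COc1cc(Br)c(OC)c(OC)c1 | intermediate
5 | di-tert-butyl squarate | CC(C)(C)OC1=C(OC(C)(C)C)C(=O)C1=O | starting material
6 | 2,3,5-trimethoxyphenyllithium | [Li]c1cc(OC)cc(OC)c1OC | intermediate
7 | lithium 2,3-di-tert-butoxy-4-oxo-1-(2,3,5-trimethoxyphenyl)cyclobut-2-en-1-olate (racemic) | [Li]OC1(C(=O)C(OC(C)(C)C)=C1OC(C)(C)C)c1cc(OC)cc(OC)c1OC | intermediate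
8 | 2,3-di-tert-butoxy-4-(2,3,5-trimethoxyphenyl)-4-(trimethylsilyloxy)cyclobut-2-en-1-one (racemic) | C[Si](C)(C)OC1(C(=O)C(OC(C)(C)C)=C1OC(C)(C)C)c1cc(OC)cc(OC)c1OC | intermediate
9 | (S)-propylene oxide | C[C@H]1CO1 | starting material
10 | lithium (2S)-1-lithiopropan-2-olate | C[C@H](O[Li])C[Li] | intermediate
11 | dilithium dialkoxide from 1,2-addition of 10 to 8 (ring centres uncontrolled) | [Li]OC1(C[C@H](C)O[Li])C(OC(C)(C)C)=C(OC(C)(C)C)C1(O[Si](C)(C)C)c1cc(OC)cc(OC)c1OC | intermediate
12 | (2S)-1-[2-tert-butoxy-3-oxo-4-(2,3,5-trimethoxyphenyl)-4-(trimethylsilyloxy)cyclobut-1-en-1-yl]propan-2-yl trifluoroacetate (C4 epimers) | O=C1C(OC(C)(C)C)=C(C[C@H](C)OC(=O)C(F)(F)F)C1(O[Si](C)(C)C)c1cc(OC)cc(OC)c1OC | intermediate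
13 | 2-tert-butoxy-3-[(2S)-2-hydroxypropyl]-4-(2,3,5-trimethoxyphenyl)-4-(trimethylsilyloxy)cyclobut-2-en-1-one (C4 epimers) | O=C1C(OC(C)(C)C)=C(C[C@H](C)O)C1(O[Si](C)(C)C)c1cc(OC)cc(OC)c1OC | intermediate
14 | (2S)-1-[2-tert-butoxy-3-oxo-4-(2,3,5-trimethoxyphenyl)-4-(trimethylsilyloxy)cyclobut-1-en-1-yl]propan-2-yl acetate (C4 epimers) | O=C1C(OC(C)(C)C)=C(C[C@H](C)OC(C)=O)C1(O[Si](C)(C)C)c1cc(OC)cc(OC)c1OC | intermediate
15 | vinylketene, aryl group cis to the ketene across C3=C4 | O=C=C(OC(C)(C)C)/C(C[C@H](C)OC(C)=O)=C(/O[Si](C)(C)C)c1cc(OC)cc(OC)c1OC | intermediate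
16 | 8a-H dienone from 6π closure (C8a transient, uncontrolled) | O=C1C(OC(C)(C)C)=C(C[C@H](C)OC(C)=O)C(O[Si](C)(C)C)=C2C(OC)=C(OC)C=C(OC)C12 | intermediate
17 | (2S)-1-[3-tert-butoxy-4-hydroxy-5,7,8-trimethoxy-1-(trimethylsilyloxy)naphthalen-2-yl]propan-2-yl acetate | Oc1c(OC(C)(C)C)c(C[C@H](C)OC(C)=O)c(O[Si](C)(C)C)c2c(OC)c(OC)cc(OC)c12 | intermediate
18 | 3-[(2S)-2-acetoxypropyl]-2-tert-butoxy-5,6,8-trimethoxy-1,4-naphthoquinone | O=C1C(OC(C)(C)C)=C(C[C@H](C)OC(C)=O)C(=O)c2c(OC)c(OC)cc(OC)c12 | intermediate
19 | 3-[(2S)-2-acetoxypropyl]-2-hydroxy-5,6,8-trimethoxy-1,4-naphthoquinone | COc1cc(OC)c2c(c1OC)C(=O)C(C[C@H](C)OC(C)=O)=C(O)C2=O | target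

Total step count: 7. Longest linear sequence: 7 steps (1 to 19); 5 and 9 enter as bought.

Steps most likely to fail

Step 4.
- What may go wrong: elimination of Li2O from the β-lithioalkoxide before it meets the ketone, electron transfer from leftover radical anion to the cyclobutenone, or O-to-O silyl migration in the adduct that would misdirect the ionisation.
- The fallback sets out from 8 and comes back at 19. It attaches the side chain last, as a radical.
- i-Bu2AlH (toluene, −78 °C) should reduce the carbonyl group of 8 to 2,3-di-tert-butoxy-4-(2,3,5-trimethoxyphenyl)-4-(trimethylsilyloxy)cyclobut-2-en-1-ol F1.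
- Oxalic acid in wet CH2Cl2 should transpose this to 2-tert-butoxy-4-(2,3,5-trimethoxyphenyl)-4-(trimethylsilyloxy)cyclobut-2-en-1-one F2.
- Thermolysis and Ag2O oxidation as in step 6 should give 2-tert-butoxy-5,6,8-trimethoxy-1,4-naphthoquinone F3, and CF3CO2H should give 2-hydroxy-5,6,8-trimethoxy-1,4-naphthoquinone F4.
- Commercial (S)-3-hydroxybutanoic acid is acetylated (Ac2O, pyridine) to (3S)-3-acetoxybutanoic acid F5.
- A silver-catalysed decarboxylative radical alkylation of F4 with F5 (AgNO3 cat., (NH4)2S2O8, MeCN–H2O, 65 °C) should place the primary radical on C3, the only free quinone carbon, and give 19. The stereocentre lies β to the radical and is untouched.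

Step 6.
- What may go wrong: loss of isobutene from the tert-butoxy-substituted ketene or enol ether in competition with a 6π closure that is slowed by crowding between the C4 silyloxy group and the C5 methoxy group.
- The fallback sets out from 5 (with 10 generated as in step 4) and comes back at 18. It moves the tert-butoxy group off the ketene carbon by building ring B from the other side.
- Addition of 10 to 5, then the (CF3CO)2O quench and methanolysis as in step 4, should give 3-tert-butoxy-4-[(2S)-2-hydroxypropyl]cyclobut-3-ene-1,2-dione F6.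
- Acetylation should give (2S)-1-(2-tert-butoxy-3,4-dioxocyclobut-1-en-1-yl)propan-2-yl acetate F7.
- One equivalent of 2,4,5-trimethoxyphenyllithium (from commercial 1-bromo-2,4,5-trimethoxybenzene and n-BuLi, −78 °C) should add to the more electrophilic carbonyl, the one next to C–OtBu. This reacts ahead of both the vinylogous ester carbonyl and the acetate, and should give (2S)-1-[2-tert-butoxy-3-hydroxy-4-oxo-3-(2,4,5-trimethoxyphenyl)cyclobut-1-en-1-yl]propan-2-yl acetate F8.
- Thermolysis in toluene and Ag2O oxidation should then close ring B at C4–C4a through an alkyl-substituted ketene and give 18.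

Step 7.
- What may go wrong: acid-induced attack of the freed C2 hydroxyl group on the side chain with loss of acetic acid, or acetyl transfer between the two oxygens.
- The fallback sets out from 18 and comes back at 19. It replaces acidolysis by addition–elimination under base.
- KOH in aqueous MeOH should displace tert-butoxide at C2 and saponify the acetate, giving 2-hydroxy-3-[(2S)-2-hydroxypropyl]-5,6,8-trimethoxy-1,4-naphthoquinone F9.
- Ac2O and pyridine should give (2S)-1-(3-acetoxy-5,7,8-trimethoxy-1,4-dioxo-1,4-dihydronaphthalen-2-yl)propan-2-yl acetate F10.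
- Brief methanolysis (NaHCO3, MeOH, 0 °C) should cleave only the quinonyl acetate, which behaves as a vinylogous mixed anhydride, and give 19.

Further compounds
F1 | step 4 | 2,3-di-tert-butoxy-4-(2,3,5-trimethoxyphenyl)-4-(trimethylsilyloxy)cyclobut-2-en-1-ol | OC1C(OC(C)(C)C)=C(OC(C)(C)C)C1(O[Si](C)(C)C)c1cc(OC)cc(OC)c1OC
F2 | step 4 | 2-tert-butoxy-4-(2,3,5-trimethoxyphenyl)-4-(trimethylsilyloxy)cyclobut-2-en-1-one | O=C1C(OC(C)(C)C)=CC1(O[Si](C)(C)C)c1cc(OC)cc(OC)c1OC
F3 | step 4 | 2-tert-butoxy-5,6,8-trimethoxy-1,4-naphthoquinone | O=C1C(OC(C)(C)C)=CC(=O)c2c(OC)c(OC)cc(OC)c12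
F4 | step 4 | 2-hydroxy-5,6,8-trimethoxy-1,4-naphthoquinone | O=C1C(O)=CC(=O)c2c(OC)c(OC)cc(OC)c12
F5 | step 4 | (3S)-3-acetoxybutanoic acid | OC(=O)C[C@H](C)OC(C)=O
F6 | step 6 | 3-tert-butoxy-4-[(2S)-2-hydroxypropyl]cyclobut-3-ene-1,2-dione | O=C1C(=O)C(OC(C)(C)C)=C1C[C@H](C)O
F7 | step 6 | (2S)-1-(2-tert-butoxy-3,4-dioxocyclobut-1-en-1-yl)propan-2-yl acetate | O=C1C(=O)C(OC(C)(C)C)=C1C[C@H](C)OC(C)=O
F8 | step 6 | (2S)-1-[2-tert-butoxy-3-hydroxy-4-oxo-3-(2,4,5-trimethoxyphenyl)cyclobut-1-en-1-yl]propan-2-yl acetate | O=C1C(C[C@H](C)OC(C)=O)=C(OC(C)(C)C)C1(O)c1cc(OC)c(OC)cc1OC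
F9 | step 7 | 2-hydroxy-3-[(2S)-2-hydroxypropyl]-5,6,8-trimethoxy-1,4-naphthoquinone | O=C1C(O)=C(C[C@H](C)O)C(=O)c2c(OC)c(OC)cc(OC)c12
F10 | step 7 | (2S)-1-(3-acetoxy-5,7,8-trimethoxy-1,4-dioxo-1,4-dihydronaphthalen-2-yl)propan-2-yl acetate | O=C1C(OC(C)=O)=C(C[C@H](C)OC(C)=O)C(=O)c2c(OC)c(OC)cc(OC)c12
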